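## The problem

Compound 21 is a C20 acid in which a cyclohexane (ring C), a δ-lactone and a gem-dimethyl oxabicyclo[3.2.1]octanone (ring A with its ether bridge) meet at one quaternary carbon. Locants used throughout count carbons and ring oxygens from the acrylic acid onward: C1 (methylene), C2, C3 (acid carbon), C4–C9 (ring C; C4 carries the acrylic acid, C7 and C8 are shared with the lactone), C10 (lactone carbonyl), O11, C12, C13 (spiro carbon), C14 (ketone), C15, C16, O17, C18, C19, C20 (CMe2); ring A is C13–C14–C15–C16–C20–C19 and O17–C18 spans C16 and C19. The lactone (C7, C8, C10, O11, C12, C13) is cis-fused to ring C and spiro to ring A at C13, the most crowded atom, flanked by the C14 ketone and the bridgehead C19. Of the six stereocentres (4R,7R,8S,13S,16S,19S), C16 and C19 are locked together by the ether bridge and can control C13, because the axial methyl on C20 covers one face of ring A at C13. C7 and C8 are vicinal and can be made together, but C7 relates to ring A only through the quaternary C13, and C4 (1,3 to C8, 1,4 to C7) has no close neighbour to control it. The fragile points are the acrylic acid (a Michael acceptor), the ring A ketone with its β-alkoxy group at C16 (retro-oxa-Michael opening under base) and C8–H, which is α to the lactone carbonyl and holds that carbonyl axial on ring C, so it can epimerise. The opening for a short route is that C3 lies within reach of C8 (C3–C2–C4–C9–C8): a temporary C3–C8 bond turns the acrylic acid into an α-methylene ketone bridging C8 and C4, a bridge that can only be cis and therefore fixes C4, and it can be cut again by a retro-Claisen reaction because C8 is the α-carbon of the lactone.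

## Retrosynthesis

**21 ⇒ 20.** The first retrosynthetic move is a bond formation: joining C3 to C8 converts the acrylic acid and the epimerisable C8–H of 21 into the bridged α-methylene keto lactone 20. The neighbouring cuts (attaching an acrylate unit to C4 by conjugate addition or coupling, or carrying an isopropenyl group for late oxidation) each need independent control of C4 and a late change of oxidation level. The bridge removes the acid, keeps C8 quaternary until the last step and ties C4 to C8. The forward reaction asks hydroxide to attack the bridging ketone rather than the lactone, and the lactone enolate to be protonated where the acyl group left.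

**20 ⇒ 19.** Cutting C2–C4 opens the five-membered ring and removes the C4 stereocentre, leaving ynone 19 with a plain cyclohexene. Cutting C3–C8 instead would require a ring C already substituted at C4, which is the problem to be avoided. The forward step is a hydrometallative reductive cyclisation in which C2 can reach C4 only on the face that carries the acyl group.

**19 ⇒ 18 + 17.** Ring C is cut at C6–C7 and C8–C9, giving the alkylidene β-keto lactone 18 and buta-1,3-diene 17. The obvious neighbour is closure of C13–C7 last, by conjugate addition of a ring A enolate onto a pre-formed cyclohexadiene ester, followed by acylation of C8. It was set aside because a β-acyloxy ketone enolate should expel the carboxylate faster than it adds to a trisubstituted enoate, and C8 would then have to be acylated beside the more acidic C14 ketone. The cycloaddition makes the quaternary C8 with both carbonyls without enolate chemistry and gives the cis ring fusion automatically. It asks the diene to choose the alkene over the ynone and the correct face of the spiro dienophile.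

**18 ⇒ 16 ⇒ 15 ⇒ 12 ⇒ 11.** The C8–C3 bond and the C7=C8 unsaturation are traced to the saturated spirolactone 11. A direct Baylis–Hillman reaction at the β-substituted lactone is not realistic, so selenium does both jobs: selenide 12 is added as its enolate to ynal 13, and selenoxide elimination gives carbinol 15. Desilylation (16) and oxidation of both carbinols deliver 18 only at the moment it is needed, so no enolisable ynone dicarbonyl is ever handled.

**11 ⇒ 9 + 10.** The C13–C7 bond and the lactone C–O bond are cut together: epoxide 9 and acrylate 10 are joined by reductive radical coupling. Enolate alkylation at C13 of a C14 ketone would face the C13/C15 regiochemistry problem and β-elimination. A cationic bicyclisation forming C13–C7 together with ring A would place C12 trans to H19, the opposite of 21. With the ether bridge already in place, the axial C20 methyl directs the acceptor to the face of the bridge.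

**9 ⇒ 8 ⇒ 7 ⇒ 6.** The C14 oxygen is introduced while the exocyclic alkene C13=C12 of 6 still activates C14. The other allylic position is the bridgehead C19 and cannot react.

**6 ⇒ 4 ⇒ 3 ⇒ 2 ⇒ 1.** The ether bridge is cut at O17–C18 (Williamson closure of diol 4 through tosylate 5, retention at C16). Ring A is cut at C19–C20 (radical cyclisation of epoxide 2, giving acetate 3 with O16 and C18 cis). The single stereocentre of 2 comes from asymmetric epoxidation of geranyl acetate 1 and is the source of all chirality.

## Roads not taken

**Alternative 1:** The cut is C13–C7 and C18–C19. A Diels–Alder reaction between dienone ester A1 and ethoxy diene A2, with Cu(OTf)2 and a tert-butyl bis(oxazoline) ligand, would give tricycle A3; its extra cyclohexene is later cleaved at C10–C18.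
- Merits: one catalytic step sets C13, C19 and C7, with the catalyst deciding absolute configuration and the cycloaddition rules deciding the relative one. In control of the C7/C13 relation this road is better than the chosen plan, which relies on facial selectivity at a spiro dienophile.
- Weak points: the reacting carbon C19 of A1 is neopentyl, and A2 carries a remote stereocentre (C4) that must be made enantiopure and matched to the catalyst. After A3 the route still has to cleave C10–C18, reduce the C12 ester beside a ketone, close the ether by oxa-Michael addition, set C8 by protonation and convert the alkyne into the acrylic acid.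
- Against it the chosen plan sets a much shorter endgame: C4, the acid and C8–H all arise in the last two steps, with no late sorting of oxidation levels.

**Alternative 2:** The cut is C7–C8. Lactone A4 would be converted with KN(SiMe3)2 and t-BuMe2SiCl into its silyl ketene acetal, which undergoes Ireland–Claisen rearrangement through a boat to acid A5.
- Merits: chirality is transferred through a cyclic transition state, so C7 and C8 follow from the C5 carbinol and the alkene geometry, and C4 is in place from the start. In C7/C8 control this is also better than the chosen plan.
- Weak points: A4 already needs the quaternary C13 with an alkenyl substituent, so the hardest bond (C13–C7) is only moved earlier. The base meets the enolisable C14 ketone with its β-alkoxy group. After A5 the ring alkene must be reduced without touching the alkyne, the PMB ether removed, the lactone closed and the alkyne carboxylated.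
- The chosen plan answers with fewer steps, no alkene/alkyne differentiation, and a C4 centre created without any earlier stereocentre at C4.

**Alternative 3:** The cut is C4–C9. Me2AlCl would activate the α-methylene lactone of A6, and the trisubstituted alkene would close ring C in an ene-type reaction to isopropenyl compound A7.
- Merits: ring C, C4 and C8–H appear in one metal-catalyst-free step, and A7 is only an allylic oxidation away from the target. In step count this road is at least as short as the chosen plan.
- Weak points: C4 rests on the folding of a flexible chain (1,4-induction from C7) and C8 on protonation of an aluminium enolate. The Lewis acid meets the β-alkoxy ketone. The final methyl-to-acid oxidation must spare the enolisable C14 ketone. A6 still needs C7 set against C13, the same facial problem as in the chosen plan.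
- The chosen plan sets against it the rigid, bridge-enforced delivery of C2 to C4 and an acid that is released at the right oxidation level.

Key step: step 13

Assumption: the allylic hydroxylation of step 5 is taken to place the C14 hydroxyl on the face of the ether bridge (anti to the CMe2 bridge); the epimer would be carried through identically, because C14 becomes a ketone in step 12.

## Route

Step 1
Reactants: 1 geranyl acetate
Product: 2 (S)-6,7-epoxygeranyl acetate
Conditions: L-fructose-derived Shi ketone (30 mol %), KHSO5 (Oxone), K2CO3, Bu4NHSO4, MeCN/CH2(OMe)2/aq. Na2B4O7 buffer, 0 °C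
Reagents that add atoms: potassium peroxymonosulfate, [K+].[O-]S(=O)(=O)OO
Why: Shi epoxidation: the dioxirane attacks the electron-rich 6,7-alkene in preference to the 2,3-alkene deactivated by the allylic acetate, and the L-series ketone should give the 6S epoxide through the spiro transition state; this centre becomes C16.

Step 2
Reactants: 2 (S)-6,7-epoxygeranyl acetate
Product: 3 [(1R,3S)-3-hydroxy-2,2-dimethyl-6-methylidenecyclohexyl]methyl acetate
Conditions: Cp2TiCl2 (2.2 equiv), Mn, THF, 25 °C; then aq. HCl
Reagents that add atoms: none
Why: Radical epoxy-ene cyclisation: Cp2TiCl (trivalent titanium, formed in situ) opens the epoxide to the tertiary C20 radical, which closes 6-endo onto the 2,3-alkene through a chair with the titanium alkoxide and the acetoxymethyl group equatorial, so O16 and C18 become cis (C19 set). The tertiary C13 radical is trapped by a second Cp2TiCl and loses hydride from the methyl group, giving the exocyclic alkene C13=C12.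

Step 3
Reactants: 3 [(1R,3S)-3-hydroxy-2,2-dimethyl-6-methylidenecyclohexyl]methyl acetate
Product: 4 (1S,3R)-3-(hydroxymethyl)-2,2-dimethyl-4-methylidenecyclohexan-1-ol
Conditions: K2CO3, MeOH, 25 °C
Reagents that add atoms: none
Why: Base-catalysed transesterification of the primary acetate; nothing else in the molecule is base-sensitive and no stereocentre is touched.

Step 4
Reactants: 4 (1S,3R)-3-(hydroxymethyl)-2,2-dimethyl-4-methylidenecyclohexan-1-ol
Product: 6 (1R,5S)-8,8-dimethyl-2-methylidene-6-oxabicyclo[3.2.1]octane, via tosylate 5 (not isolated)
Conditions: TsCl, pyridine, CH2Cl2, 0 °C; then NaH, THF, 50 °C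
Reagents that add atoms: none
Why: The primary hydroxyl is sulfonylated far faster than the neopentyl secondary one; the C16 alkoxide then displaces the tosylate at C18 (Williamson ether synthesis, 5-exo-tet) through the diaxial chair, which is accessible because O16 and C18 are cis.

Step 5
Reactants: 6 (1R,5S)-8,8-dimethyl-2-methylidene-6-oxabicyclo[3.2.1]octane
Product: 7 (1S,3R,5S)-8,8-dimethyl-2-methylidene-6-oxabicyclo[3.2.1]octan-3-ol
Conditions: SeO2 (0.5 equiv), t-BuOOH, CH2Cl2, 25 °C
Reagents that add atoms: tert-butyl hydroperoxide, CC(C)(C)OO
Why: Riley allylic oxidation (ene reaction, then [2,3]-shift): only the C14 methylene can react, because the other allylic hydrogen sits at the bridgehead C19. The oxygen should arrive anti to the CMe2 bridge; this centre is removed in step 12.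

Step 6
Reactants: 7 (1S,3R,5S)-8,8-dimethyl-2-methylidene-6-oxabicyclo[3.2.1]octan-3-ol
Product: 8 triethyl{[(1S,3R,5S)-8,8-dimethyl-2-methylidene-6-oxabicyclo[3.2.1]octan-3-yl]oxy}silane
Conditions: Et3SiCl, imidazole, DMF, 25 °C
Reagents that add atoms: chlorotriethylsilane, CC[Si](Cl)(CC)CC
Why: Routine silylation; the ether masks O14 through the radical coupling and the enolate steps and is removed together with the alkynyl silane in step 11.

Step 7
Reactants: 8 triethyl{[(1S,3R,5S)-8,8-dimethyl-2-methylidene-6-oxabicyclo[3.2.1]octan-3-yl]oxy}silane
Product: 9 spiro-epoxide at C13–C12 (oxirane oxygen on the face of the ether bridge)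
Conditions: m-CPBA, NaHCO3, CH2Cl2, 0 °C
Reagents that add atoms: 3-chloroperoxybenzoic acid, OOC(=O)c1cccc(Cl)c1
Why: Prilezhaev epoxidation of the only alkene, expected anti to the CMe2 bridge; the configuration at C13 is of no consequence, because step 8 passes through the planar C13 radical.

Step 8
Reactants: 9 spiro-epoxide at C13–C12; 10 2,2,2-trifluoroethyl acrylate
Product: 11 8,8-dimethyl-3-[(triethylsilyl)oxy]spiro[6-oxabicyclo[3.2.1]octane-2,3'-oxan]-6'-one (C7 on the face of the ether bridge)
Conditions: Cp2TiCl2 (20 mol %), Zn, 2,4,6-collidine·HCl, THF, 25 °C
Reagents that add atoms: none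
Why: Reductive epoxide–acrylate coupling (Giese addition of the C13 radical formed by Cp2TiCl opening of the epoxide). C13 is set here: the top lobe of the radical points into the axial C20 methyl, so the acrylate should enter from the face of the O17–C18 bridge, which makes C7 equatorial and C12 axial. Reduction and protonation of the ester radical and attack of the C12 titanium alkoxide on the activated ester then close the δ-lactone.

Step 9
Reactants: 11 silyl-protected spirolactone
Product: 12 C8-phenylselanyl derivative of 11 (either configuration at C8)
Conditions: LiN(i-Pr)2, THF, −78 °C; then PhSeBr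
Reagents that add atoms: phenylselanyl bromide, Br[Se]c1ccccc1
Why: Selenenylation of the lactone lithium enolate; C8 is the only enolisable position and its configuration is lost again in step 10.

Step 10
Reactants: 12 C8-phenylselanyl lactone; 13 3-(trimethylsilyl)prop-2-ynal
Product: 15 unsaturated lactone (C7=C8) with a 1-hydroxy-3-(trimethylsilyl)prop-2-ynyl group on C8, via hydroxy selenide 14 (not isolated)
Conditions: LiN(i-Pr)2, THF, −78 °C; 13; AcOH; then H2O2, pyridine, CH2Cl2, 0 → 25 °C
Reagents that add atoms: none
Why: Aldol addition of the α-selanyl lactone enolate to the ynal makes the C8–C3 bond. Oxidation to the selenoxide and syn-elimination away from the carbinol (the usual regiochemistry of β-hydroxy selenoxides) places the double bond at C7=C8, giving a Baylis–Hillman-type alcohol that a direct Baylis–Hillman reaction at a β-substituted lactone could not provide. The carbinol configuration is irrelevant.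

Step 11
Reactants: 15 silylated unsaturated lactone carbinol
Product: 16 unsaturated lactone diol (free C14–OH and C3–OH; terminal alkyne)
Conditions: Bu4NF, AcOH, THF, 0 → 25 °C
Reagents that add atoms: none
Why: Fluoride cleaves the O–SiEt3 and the alkynyl C–SiMe3 bonds in one operation; the acetic acid buffer keeps the unsaturated lactone from base-induced damage.

Step 12
Reactants: 16 unsaturated lactone diol; 17 buta-1,3-diene
Product: 19 cis-fused cyclohexene spirolactone bearing the propynoyl group on C8 and the C14 ketone, via dienophile 18 (not isolated)
Conditions: Dess–Martin periodinane, NaHCO3, CH2Cl2, 0 → 25 °C; then 17 (excess), ZnCl2 (20 mol %), CH2Cl2, −20 → 25 °C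
Reagents that add atoms: none
Why: Dess–Martin oxidation of both carbinols gives the alkylidene β-keto lactone 18, whose C7=C8 bond is activated by two carbonyls and undergoes the Diels–Alder reaction while the singly activated ynone is left (ZnCl2 chelates the 1,3-dicarbonyl). Suprafacial addition makes C6 and C9 cis, so the lactone is cis-fused and the propynoyl group shares a face with H7. C7 and C8 are set relative to C13 by approach of the diene to the face that looks toward the flat C14 carbonyl, not toward C19 with its hydrogen and the C18 methylene.

Step 13
Reactants: 19 cis-fused propynoyl cyclohexene spirolactone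
Product: 20 bridged keto lactone with an α-methylene cyclopentanone spanning C8 and C4
Conditions: Pd(OAc)2 (5 mol %), PPh3 (10 mol %), AcOH, Et3SiH, toluene, 25 → 50 °C
Reagents that add atoms: none
Why: This is a palladium-catalysed reductive cyclisation of a 1,6-enyne (ynone C1≡C2–C3 and alkene C4=C5, linked through C8 and C9), in which Et3SiH and AcOH convert Pd(OAc)2 into a divalent palladium hydride, H–Pd–OAc. The hydride adds syn across the ynone, hydrogen going to the terminal C1 and palladium to C2, the normal sense for a conjugated alkyne. The alkenylpalladium inserts the C4=C5 alkene in a 5-exo-trig closure (ring C8–C3–C2–C4–C9), forming C2–C4 and the bicyclo[3.2.1]octanone; the 6-endo mode (attack at C5) would give a bicyclo[2.2.2]octane through a poorer four-centre geometry. The C5 alkylpalladium is then reduced by the silane (H–Pd–alkyl, reductive elimination), and the zerovalent palladium released is returned to the hydride by AcOH. The new stereocentre C4 is controlled by the tether: C3 is bound to C8, so C2 can reach C4 only on the face of ring C that carries the acyl group, through the half-chair in which the propynoyl group is pseudo-axial. Selectivity is needed against β-hydride elimination at C5 and against plain conjugate reduction of the ynone; excess silane and the quaternary C8, which holds the alkene next to C2, should secure it. The ketone, lactone and ether are spectators under these nearly neutral conditions.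

Step 14
Reactants: 20 bridged methylene keto lactone
Product: 21 target acid (4R,7R,8S,13S,16S,19S)
Conditions: LiOH, THF/H2O, 0 °C; then aq. HCl to pH 3
Reagents that add atoms: lithium hydroxide, [Li+].[OH-]
Why: Retro-Claisen cleavage of a non-enolisable β-keto lactone: hydroxide adds to the strained bridging ketone C3 and the tetrahedral intermediate expels C8 as the lactone enolate; cleavage on the lactone side would need a bridgehead ketone enolate and should not compete. The enolate is protonated on the face the carboxyl group has just left (the equatorial direction on ring C, beside the nascent acid), so C8–H replaces C8–C3 with retention and the lactone stays cis-fused; acidification recloses any opened lactone.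

## Compound list

1 | geranyl acetate, (2E)-3,7-dimethylocta-2,6-dien-1-yl acetate | CC(=O)OC/C=C(\C)CCC=C(C)C | starting material
2 | (S)-6,7-epoxygeranyl acetate, (2E)-5-[(2S)-3,3-dimethyloxiran-2-yl]-3-methylpent-2-en-1-yl acetate | CC(=O)OC/C=C(\C)CC[C@@H]1OC1(C)C | intermediate
3 | [(1R,3S)-3-hydroxy-2,2-dimethyl-6-methylidenecyclohexyl]methyl acetate | CC(=O)OC[C@@H]1C(=C)CC[C@H](O)C1(C)C | intermediate
4 | (1S,3R)-3-(hydroxymethyl)-2,2-dimethyl-4-methylidenecyclohexan-1-ol | OC[C@@H]1C(=C)CC[C@H](O)C1(C)C | intermediate
5 | [(1R,3S)-3-hydroxy-2,2-dimethyl-6-methylidenecyclohexyl]methyl 4-methylbenzenesulfonate (not isolated) | Cc1ccc(cc1)S(=O)(=O)OC[C@@H]1C(=C)CC[C@H](O)C1(C)C | intermediate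
6 | (1R,5S)-8,8-dimethyl-2-methylidene-6-oxabicyclo[3.2.1]octane | C=C1CC[C@@H]2OC[C@H]1C2(C)C | intermediate
7 | (1S,3R,5S)-8,8-dimethyl-2-methylidene-6-oxabicyclo[3.2.1]octan-3-ol (C14 hydroxyl on the face of the ether bridge) | C=C1[C@H](O)C[C@@H]2OC[C@H]1C2(C)C | intermediate
8 | triethyl{[(1S,3R,5S)-8,8-dimethyl-2-methylidene-6-oxabicyclo[3.2.1]octan-3-yl]oxy}silane | C=C1[C@H](O[Si](CC)(CC)CC)C[C@@H]2OC[C@H]1C2(C)C | intermediate
9 | triethyl{[8,8-dimethylspiro[6-oxabicyclo[3.2.1]octane-2,2'-oxiran]-3-yl]oxy}silane (oxirane oxygen and silyloxy group on the face of the ether bridge) | C1O[C@@]12[C@H](O[Si](CC)(CC)CC)C[C@@H]3OC[C@H]2C3(C)C | intermediate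
10 | 2,2,2-trifluoroethyl prop-2-enoate | C=CC(=O)OCC(F)(F)F | starting material
11 | 8,8-dimethyl-3-[(triethylsilyl)oxy]spiro[6-oxabicyclo[3.2.1]octane-2,3'-oxan]-6'-one (C7 on the face of the ether bridge, C12 on the face of C20) | O=C1OC[C@@]2(CC1)[C@H](O[Si](CC)(CC)CC)C[C@@H]3OC[C@H]2C3(C)C | intermediate
12 | 5'-(phenylselanyl) derivative of 11 (selenium on C8, either configuration) | O=C1OC[C@@]2(CC1[Se]c1ccccc1)[C@H](O[Si](CC)(CC)CC)C[C@@H]3OC[C@H]2C3(C)C | intermediate
13 | 3-(trimethylsilyl)prop-2-ynal | O=CC#C[Si](C)(C)C | starting material
14 | 5'-[1-hydroxy-3-(trimethylsilyl)prop-2-yn-1-yl]-5'-(phenylselanyl) derivative of 11 (diastereomers at C8 and C3; not isolated) | O=C1OC[C@@]2(CC1([Se]c1ccccc1)C(O)C#C[Si](C)(C)C)[C@H](O[Si](CC)(CC)CC)C[C@@H]3OC[C@H]2C3(C)C | intermediate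
15 | 5'-[1-hydroxy-3-(trimethylsilyl)prop-2-yn-1-yl]-8,8-dimethyl-3-[(triethylsilyl)oxy]spiro[6-oxabicyclo[3.2.1]octane-2,3'-pyran]-6'(2'H)-one (C7=C8; either carbinol epimer) | O=C1OC[C@@]2(C=C1C(O)C#C[Si](C)(C)C)[C@H](O[Si](CC)(CC)CC)C[C@@H]3OC[C@H]2C3(C)C | intermediate
16 | 3-hydroxy-5'-(1-hydroxyprop-2-yn-1-yl)-8,8-dimethylspiro[6-oxabicyclo[3.2.1]octane-2,3'-pyran]-6'(2'H)-one | O=C1OC[C@@]2(C=C1C(O)C#C)[C@H](O)C[C@@H]3OC[C@H]2C3(C)C | intermediate
17 | buta-1,3-diene | C=CC=C | starting material
18 | 8,8-dimethyl-5'-(prop-2-ynoyl)spiro[6-oxabicyclo[3.2.1]octane-2,3'-pyran]-3,6'(2'H)-dione (not isolated) | O=C1OC[C@@]2(C=C1C(=O)C#C)C(=O)C[C@@H]3OC[C@H]2C3(C)C | intermediate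
19 | cis-fused cyclohexene (C4=C5) spirolactone with prop-2-ynoyl on C8 (on the face of H7) and the C14 ketone; configuration at C7, C13, C16 and C19 as in 21 | C1=CC[C@@H]2[C@@](C1)(C(=O)C#C)C(=O)OC[C@]21C(=O)C[C@@H]2OC[C@H]1C2(C)C | intermediate
20 | bridged keto lactone: 2-methylidenecyclopentanone (C8–C3–C2–C4–C9) fused across ring C, C8 quaternary | O=C1C(=C)[C@@H]2CC[C@@H]3[C@]1(C2)C(=O)OC[C@]31C(=O)C[C@@H]2OC[C@H]1C2(C)C | intermediate
21 | target: 2-substituted prop-2-enoic acid, (4R,7R,8S,13S,16S,19S) in the locants defined above | C=C(C(=O)O)[C@@H]1CC[C@@H]2[C@H](C1)C(=O)OC[C@]21C(=O)C[C@@H]2OC[C@H]1C2(C)C | target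

## Step count and least certain steps

Total step count: 14. Longest linear sequence: 14 steps from geranyl acetate 1; compounds 10, 13 and 17 and the epoxidation catalyst are purchased.

**Step 13 (key step).** The alkylpalladium at C5 may undergo β-hydride elimination toward C6 before the silane reduces it, the palladium hydride may simply reduce the ynone, or the phosphine may add to the ynone. The fallback sets out from 19 and uses tin radical chemistry: Bu3SnH and AIBN in benzene at 80 °C add a stannyl radical to C1, and the α-keto vinyl radical at C2 closes 5-exo onto C4 on the same tether-imposed face. The C5 radical is then reduced, giving vinylstannane F1. Protodestannylation with HCl in CH2Cl2 returns to the route at 20.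

**Step 12.** Facial discrimination at C7 may be poor, since the two faces of the spiro dienophile differ only by a carbonyl versus a tertiary CH. The very electrophilic dienophile may also react or decompose at the ynone.

**Step 8.** The C13 radical may be reduced by a second Cp2TiCl before it adds, followed by loss of a β-oxygen (deoxygenation), and the axial silyloxy group next to C13 may erode the facial preference. The fallback sets out from epoxide 9 and replaces the radical by an enamine:
- Meinwald rearrangement with BF3·OEt2 gives aldehyde F2.
- Its pyrrolidine enamine F3 (not isolated) undergoes Stork enamine Michael addition to methyl acrylate in MeCN at reflux; hydrolysis gives aldehyde ester F4, with the new chain again anti to the axial C20 methyl.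
- NaBH4 reduces the neopentyl aldehyde and the C12 alkoxide closes onto the methyl ester, returning to the route at 11.

**Step 14.** Hydroxide may open the lactone or add to the methylene ketone faster than it attacks C3, ring A may open by retro-oxa-Michael reaction, and prolonged aqueous base may epimerise C8 to the trans-fused lactone. The fallback sets out from 20 and separates cleavage from unmasking of the acid. LiOCH2CH=CH2 (from allyl alcohol and LiN(SiMe3)2) in THF at −40 °C, quenched cold with AcOH so that the enolate is protonated kinetically, gives allyl ester F5. Pd(PPh3)4 and morpholine then remove the allyl group under neutral conditions and return to the route at 21.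

## Further compounds

F1 | step 13 | (tributylstannyl)methylidene analogue of 20 (vinylstannane at C1) | O=C1C(=C[Sn](CCCC)(CCCC)CCCC)[C@@H]2CC[C@@H]3[C@]1(C2)C(=O)OC[C@]31C(=O)C[C@@H]2OC[C@H]1C2(C)C
F2 | step 8 | 8,8-dimethyl-3-[(triethylsilyl)oxy]-6-oxabicyclo[3.2.1]octane-2-carbaldehyde (either configuration at C13) | O=CC1[C@H](O[Si](CC)(CC)CC)C[C@@H]2OC[C@H]1C2(C)C
F3 | step 8 | pyrrolidine enamine of F2 (not isolated) | C1CCN(C1)C=C2[C@H](O[Si](CC)(CC)CC)C[C@@H]3OC[C@H]2C3(C)C
F4 | step 8 | methyl 3-{2-formyl-8,8-dimethyl-3-[(triethylsilyl)oxy]-6-oxabicyclo[3.2.1]octan-2-yl}propanoate (chain on the face of the ether bridge) | O=C[C@@]1(CCC(=O)OC)[C@H](O[Si](CC)(CC)CC)C[C@@H]2OC[C@H]1C2(C)C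
F5 | step 14 | prop-2-en-1-yl ester of 21 | C=C(C(=O)OCC=C)[C@@H]1CC[C@@H]2[C@H](C1)C(=O)OC[C@]21C(=O)C[C@@H]2OC[C@H]1C2(C)C
A1 | alternative 1 | methyl 3,3-dimethyl-6-oxocyclohexa-1,4-diene-1-carboxylate | COC(=O)C1=CC(C)(C)C=CC1=O
A2 | alternative 1 | {[3-(1-ethoxyethenyl)cyclohex-3-en-1-yl]ethynyl}tri(propan-2-yl)silane (C4 configured as in A3) | C=C(OCC)C1=CCC[C@H](C1)C#C[Si](C(C)C)(C(C)C)C(C)C
A3 | alternative 1 | tricyclic enol ether with C13, C19 and C7 set and the ring A enone retained | CC(C)[Si](C(C)C)(C(C)C)C#C[C@@H]1CC[C@@H]2C(C1)=C(OCC)C[C@H]1C(C)(C)C=CC(=O)[C@@]21C(=O)OC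
A4 | alternative 2 | δ-lactone (C10–O–C5) with the silylalkynyl group on C4 cis to the (E)-alkenyl chain on C5 that ends at C13 (PMB ether on C12) | O=C1CC[C@H](C#C[Si](C(C)C)(C(C)C)C(C)C)[C@@H](O1)/C=C/[C@]1(COCc2ccc(OC)cc2)C(=O)C[C@@H]2OC[C@H]1C2(C)C
A5 | alternative 2 | cyclohexene carboxylic acid with C4, C7 and C8 set, PMB ether on C12 | CC(C)[Si](C(C)C)(C(C)C)C#C[C@@H]1C=C[C@H]([C@H](C1)C(=O)O)[C@]1(COCc2ccc(OC)cc2)C(=O)C[C@@H]2OC[C@H]1C2(C)C
A6 | alternative 3 | α-methylene spirolactone with a 4-methylpent-3-enyl chain on C7 | CC(C)=CCC[C@@H]1C(=C)C(=O)OC[C@]12C(=O)C[C@@H]3OC[C@H]2C3(C)C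
A7 | alternative 3 | complete skeleton with isopropenyl on C4 | CC(=C)[C@@H]1CC[C@@H]2[C@H](C1)C(=O)OC[C@]21C(=O)C[C@@H]2OC[C@H]1C2(C)C
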